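**Retrosynthetic overview**

1. Core labels: C1 enone carbonyl, C2, C3 (styryl-bearing), C4 bridgehead, C8 bridging carbonyl, C5 bridgehead between the two carbonyls, C6 (catechol-bearing), C7 (resorcinol-bearing). The plan rests on the seven-membered ring C1–C2–C3–C4–C7–C6–C5 inside the bicyclo[3.2.1]octenedione: with its vicinal aryl carbons C6/C7 it is a cyclohepta-1,4-diene in disguise.
2. Ring 1 (seven-membered): a chiral dirhodium carboxylate turns styryl diazoacetate 5 into a vinylcarbene that cyclopropanates Z-siloxydiene 11; Cope ring expansion gives 13 with C6/C7 trans, a C1 silyl enol ether and a C3 enoate.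
3. Rings 2 and 3 (five- and six-membered, closed together): C8 is placed on C5 as a masked formyl group anti to the C6 aryl, then a SmI2 ketyl–enoate closure makes C8–C4.
4. Endgame: C3 ester to aldehyde to E-styryl (Horner–Wadsworth–Emmons), C1 and C8 to ketones, C2=C3 by Saegusa–Ito oxidation, six-fold O-demethylation last.
5. 5 comes from 3,5-dimethoxybenzaldehyde (3 steps); 11 from 4-iodo-1,2-dimethoxybenzene and but-3-yn-2-ol (4 steps).

Key step: step 8

Assumption: Rh2(R-DOSP)4 is assigned from its known (1R,2R) sense in styrene cyclopropanation by styryl diazoacetates with the donor group cis to the alkene's unsaturated substituent; should the siloxydiene reverse this sense, Rh2(S-DOSP)4 would be used in the same step.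

Names of the ring compounds use the core labels above; absolute configuration is as in the SMILES of the compound list.

**Route**

Step 1
Reactants: 1 3,5-dimethoxybenzaldehyde; 2 (2-carboxyethyl)triphenylphosphonium bromide
Product: 3 (E)-4-(3,5-dimethoxyphenyl)but-3-enoic acid
Conditions: KOC(CH3)3 (2.2 equiv), THF, 0 °C → rt; then 1 M HCl
Reagents that add atoms: none
Why: Wittig olefination with the carboxylate-bearing ylide, which with aromatic aldehydes should give mainly the E alkene (minor Z isomer removed by crystallisation); no stereocentre is formed.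

Step 2
Reactants: 3 (E)-4-(3,5-dimethoxyphenyl)but-3-enoic acid
Product: 4 methyl (E)-4-(3,5-dimethoxyphenyl)but-3-enoate
Conditions: MeOH, H2SO4 (cat.), 65 °C
Reagents that add atoms: methanol, CO
Why: Fischer esterification; the double bond stays in conjugation with the arene, so no isomer problem is expected.

Step 3
Reactants: 4 methyl (E)-4-(3,5-dimethoxyphenyl)but-3-enoate
Product: 5 methyl (E)-2-diazo-4-(3,5-dimethoxyphenyl)but-3-enoate
Conditions: p-ABSA, DBU, MeCN, 0 °C; used promptly, stored cold
Reagents that add atoms: 4-acetamidobenzenesulfonyl azide (p-ABSA), CC(=O)Nc1ccc(cc1)S(=O)(=O)N=[N+]=[N-]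
Why: Regitz diazo transfer onto the dienolate of the doubly activated CH2 gives the E-styryl diazoacetate, the standard access to donor/acceptor vinylcarbene precursors.

Step 4
Reactants: 6 4-iodo-1,2-dimethoxybenzene; 7 but-3-yn-2-ol (racemic)
Product: 8 4-(3,4-dimethoxyphenyl)but-3-yn-2-ol (racemic)
Conditions: PdCl2(PPh3)2 (2 mol %), CuI (4 mol %), Et3N, THF, rt
Reagents that add atoms: none
Why: Sonogashira coupling of an aryl iodide with a terminal alkyne; the free propargylic alcohol is tolerated.

Step 5
Reactants: 8 4-(3,4-dimethoxyphenyl)but-3-yn-2-ol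
Product: 9 (Z)-4-(3,4-dimethoxyphenyl)but-3-en-2-ol (racemic)
Conditions: H2 (1 atm), Pd/CaCO3 poisoned with Pb(OAc)2 (Lindlar catalyst), quinoline, EtOAc, rt
Reagents that add atoms: none
Why: Lindlar semihydrogenation adds H2 syn to the alkyne and so gives the Z alkene, with quinoline holding back over-reduction.

Step 6
Reactants: 9 (Z)-4-(3,4-dimethoxyphenyl)but-3-en-2-ol
Product: 10 (Z)-4-(3,4-dimethoxyphenyl)but-3-en-2-one
Conditions: Dess–Martin periodinane, pyridine, CH2Cl2, 0 °C, dark
Reagents that add atoms: none
Why: Dess–Martin oxidation of the allylic alcohol under pyridine buffer and without light should keep the acid- and light-sensitive Z enone from isomerising.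

Step 7
Reactants: 10 (Z)-4-(3,4-dimethoxyphenyl)but-3-en-2-one
Product: 11 (Z)-2-(tert-butyldimethylsilyloxy)-4-(3,4-dimethoxyphenyl)buta-1,3-diene
Conditions: KN(SiMe3)2, TBSCl, THF, −78 °C
Reagents that add atoms: tert-butyldimethylsilyl chloride, CC(C)(C)[Si](C)(C)Cl
Why: Kinetic enolisation of the methyl ketone and O-silylation; the enolate is cross-conjugated, so the Z C=C bond keeps its full double-bond character, and no Lewis acid is present that could isomerise it through a siloxyallyl cation.

Step 8
Reactants: 5 methyl (E)-2-diazo-4-(3,5-dimethoxyphenyl)but-3-enoate; 11 (Z)-2-(tert-butyldimethylsilyloxy)-4-(3,4-dimethoxyphenyl)buta-1,3-diene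
Product: 13 methyl (3S,4R)-6-(tert-butyldimethylsilyloxy)-4-(3,4-dimethoxyphenyl)-3-(3,5-dimethoxyphenyl)cyclohepta-1,5-diene-1-carboxylate, via cis-divinylcyclopropane 12 (not isolated)
Conditions: Rh2(R-DOSP)4 (1 mol %), 11 (1.2 equiv), slow addition of 5, toluene–hexanes, −40 °C → rt; then toluene, 100 °C
Reagents that add atoms: none
Why: Rh2(R-DOSP)4 converts 5 into a donor/acceptor vinylcarbene that cyclopropanates the terminal siloxy-substituted C1=C2 alkene of 11 (bonds C3–C2 and C3–C1) with the two alkenyl groups cis, and cis-divinylcyclopropane 12 then undergoes a [3,3] Cope shift through the obligatory boat transition state that breaks C1–C3 and forms C6–C7. The closest known reaction type is the dirhodium-catalysed tandem cyclopropanation/Cope rearrangement (formal (4+3) cycloaddition) of styryl diazoacetates with dienes, 2-siloxydienes and Z-dienes included. The seven-membered ring C1–C2–C3–C4–C7–C6–C5 is closed pericyclically by this sigmatropic ring expansion, not by an ionic or radical cyclisation. C6 and C7 are set relative to each other by the two alkene geometries (the E-aryl of the carbene part points outward and the Z-aryl of the diene part inward in the boat, hence trans), and their absolute sense by the face selectivity of the chiral dirhodium carboxylate in the cyclopropanation, which the concerted shift passes on. The step needs attack on the silyl enol ether alkene and not on the Z-styrenyl alkene or the electron-rich arenes, which the higher nucleophilicity and terminal position of that alkene and the non-polar medium should secure, and it needs the cis-divinyl isomer, which the donor-syn preference of these carbenes favours. The push–pull substitution of the breaking C1–C3 bond should lower the Cope barrier enough to offset the inward Z-aryl group, hence only moderate heating.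

Step 9
Reactants: 13 trans-diaryl cycloheptadiene (C1 silyl enol ether, C3 enoate)
Product: 14 C1 ketone carrying a dimethoxymethyl group (C8) on C5, trans to the C6 aryl; C3=C4 enoate unchanged
Conditions: HC(OMe)3, TMSOTf (0.2 equiv), CH2Cl2, −78 °C; pyridine quench at −78 °C
Reagents that add atoms: trimethyl orthoformate, COC(OC)OC
Why: Mukaiyama-type (Noyori) alkylation of the silyl enol ether by the dimethoxycarbenium ion at C5; the electrophile should approach the face opposite the adjacent C6 aryl, and because C5 stays epimerisable next to the ketone the 5,6-trans isomer is also the thermodynamic one.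

Step 10
Reactants: 14 keto acetal
Product: 15 C1 alcohol (epimer mixture at C1) with the C5 dimethoxymethyl group and the C3=C4 enoate
Conditions: NaBH4, CeCl3·7H2O, MeOH, −78 → −40 °C
Reagents that add atoms: none
Why: Luche reduction takes the ketone in preference to the enoate and leaves the acetal; it masks C1 so that C5 can no longer epimerise or C3=C4 migrate, and the uncontrolled C1 carbinol centre is harmless because C1 is re-oxidised in step 17.

Step 11
Reactants: 15 hydroxy acetal
Product: 17 C1 triethylsilyl ether with a formyl group (C8) on C5 trans to the C6 aryl and the C3=C4 enoate, via collidinium acetal salt 16 (not isolated)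
Conditions: TESOTf (3 equiv), 2,4,6-collidine (4.5 equiv), CH2Cl2, 0 °C; then H2O
Reagents that add atoms: triethylsilyl trifluoromethanesulfonate, CC[Si](CC)(CC)OS(=O)(=O)C(F)(F)F; water, O
Why: The silyl triflate silylates the alcohol and, with collidine, converts the dimethyl acetal into a collidinium salt that water hydrolyses to the aldehyde (Fujioka-type acetal cleavage); the medium is never acidic, so the β-silyloxy aldehyde should neither eliminate nor epimerise at C5, and collidine traps the oxocarbenium ion before the neighbouring arene can.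

Step 12
Reactants: 17 silyloxy aldehyde
Product: 18 bicyclo[3.2.1]octane: C8 carbinol bridging C5 and C4, methyl ester on sp3 C3, C1 triethylsilyl ether (C1, C3 and C8 as formed, all later sp2)
Conditions: SmI2 (2.5 equiv), HMPA, t-BuOH (2 equiv), THF, −78 → 0 °C, high dilution
Reagents that add atoms: none
Why: SmI2 ketyl–olefin cyclisation: the C8 ketyl adds 5-exo to C4, the β-carbon of the enoate, closing the five-membered ring C8–C5–C6–C7–C4 and with it the six-membered ring; as C8 sits on C5 anti to the C6 aryl it can only reach the face of C4 syn to the C7 aryl, which fixes the C4 bridgehead.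

Step 13
Reactants: 18 bicyclic hydroxy ester
Product: 19 diol: C3 hydroxymethyl, C8 carbinol, C1 triethylsilyl ether
Conditions: LiAlH4, THF, 0 °C; Fieser work-up
Reagents that add atoms: none
Why: Hydride reduction of the ester to the primary alcohol, with silyl and aryl ethers inert; a γ-lactone between the C8 oxygen and the ester, should it have formed in step 12, gives the same diol.

Step 14
Reactants: 19 diol
Product: 20 keto aldehyde: C8 ketone, C3 formyl, C1 triethylsilyl ether
Conditions: Dess–Martin periodinane (3 equiv), pyridine, CH2Cl2, 0 °C → rt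
Reagents that add atoms: none
Why: Dess–Martin oxidation of both alcohols; the C8 ketone is flanked by two bridgeheads and cannot enolise, so C4 and C5 are safe.

Step 15
Reactants: 21 3,4-dimethoxybenzyl alcohol
Product: 22 diethyl (3,4-dimethoxybenzyl)phosphonate
Conditions: P(OEt)3, ZnI2, toluene, 110 °C
Reagents that add atoms: triethyl phosphite, CCOP(OCC)OCC
Why: Zinc-diiodide-mediated Arbuzov-type conversion of an electron-rich benzylic alcohol into its phosphonate in one operation.

Step 16
Reactants: 20 keto aldehyde; 22 diethyl (3,4-dimethoxybenzyl)phosphonate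
Product: 24 C1 alcohol with the E-3,4-dimethoxystyryl group on sp3 C3 and the C8 ketone, via TES ether 23 (not isolated)
Conditions: 22, NaN(SiMe3)2, THF, −78 °C; add 20, −78 → 0 °C; then 1 M HCl, 0 °C → rt
Reagents that add atoms: none
Why: Horner–Wadsworth–Emmons olefination, E-selective for benzylic phosphonates and faster at the aldehyde than at the hindered non-enolisable C8 ketone (epimerisation at C3 is irrelevant); the acidic work-up then removes the triethylsilyl ether.

Step 17
Reactants: 24 hydroxy styryl ketone
Product: 25 diketone: C1 and C8 ketones, E-styryl on sp3 C3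
Conditions: Dess–Martin periodinane, pyridine, CH2Cl2, 0 °C → rt
Reagents that add atoms: none
Why: Dess–Martin oxidation of the secondary alcohol; C5 between the two ketones is a bridgehead and cannot enolise (Bredt), so no epimerisation is possible.

Step 18
Reactants: 25 diketone
Product: 27 hexa-O-methyljezonodione, via TMS enol ether 26 (not isolated)
Conditions: TMSOTf, Et3N, CH2Cl2, 0 °C; then Pd(OAc)2, MeCN, rt
Reagents that add atoms: none
Why: Saegusa–Ito oxidation: the C1 ketone can enolise only towards C2, and β-hydride elimination from the palladium enolate takes the C3 hydrogen, giving C2=C3 in conjugation with both the ketone and the styryl group.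

Step 19
Reactants: 27 hexa-O-methyljezonodione
Product: 28 jezonodione
Conditions: BBr3 (excess), CH2Cl2, −78 → 0 °C; then H2O
Reagents that add atoms: none
Why: Lewis-acid cleavage of the six aryl methyl ethers with boron tribromide; none of the four stereocentres is epimerisable (C4 and C5 are bridgeheads, C6 and C7 carry no acidic hydrogen).

**Compound list**

1 | 3,5-dimethoxybenzaldehyde | COc1cc(C=O)cc(OC)c1 | starting material
2 | (2-carboxyethyl)triphenylphosphonium bromide | OC(=O)CC[P+](c1ccccc1)(c1ccccc1)c1ccccc1.[Br-] | starting material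
3 | (E)-4-(3,5-dimethoxyphenyl)but-3-enoic acid | OC(=O)C/C=C/c1cc(OC)cc(OC)c1 | intermediate
4 | methyl (E)-4-(3,5-dimethoxyphenyl)but-3-enoate | COC(=O)C/C=C/c1cc(OC)cc(OC)c1 | intermediate
5 | methyl (E)-2-diazo-4-(3,5-dimethoxyphenyl)but-3-enoate | COC(=O)C(=[N+]=[N-])/C=C/c1cc(OC)cc(OC)c1 | intermediate
6 | 4-iodo-1,2-dimethoxybenzene | COc1ccc(I)cc1OC | starting material
7 | but-3-yn-2-ol (racemic) | CC(O)C#C | starting material
8 | 4-(3,4-dimethoxyphenyl)but-3-yn-2-ol (racemic) | CC(O)C#Cc1ccc(OC)c(OC)c1 | intermediate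
9 | (Z)-4-(3,4-dimethoxyphenyl)but-3-en-2-ol (racemic) | CC(O)/C=C\c1ccc(OC)c(OC)c1 | intermediate
10 | (Z)-4-(3,4-dimethoxyphenyl)but-3-en-2-one | CC(=O)/C=C\c1ccc(OC)c(OC)c1 | intermediate
11 | (Z)-2-(tert-butyldimethylsilyloxy)-4-(3,4-dimethoxyphenyl)buta-1,3-diene | C=C(O[Si](C)(C)C(C)(C)C)/C=C\c1ccc(OC)c(OC)c1 | intermediate
12 | methyl 2-(tert-butyldimethylsilyloxy)-2-[(Z)-2-(3,4-dimethoxyphenyl)ethenyl]-1-[(E)-2-(3,5-dimethoxyphenyl)ethenyl]cyclopropane-1-carboxylate, the two alkenyl groups cis | COC(=O)[C@@]1(/C=C/c2cc(OC)cc(OC)c2)C[C@]1(O[Si](C)(C)C(C)(C)C)/C=C\c1ccc(OC)c(OC)c1 | intermediate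
13 | methyl (3S,4R)-6-(tert-butyldimethylsilyloxy)-4-(3,4-dimethoxyphenyl)-3-(3,5-dimethoxyphenyl)cyclohepta-1,5-diene-1-carboxylate (core: C1 silyl enol ether C1=C5, C3 enoate C3=C4, C6 R, C7 S, aryls trans) | CC(C)(C)[Si](C)(C)OC1=C[C@H](c2ccc(OC)c(OC)c2)[C@@H](c2cc(OC)cc(OC)c2)C=C(C(=O)OC)C1 | intermediate
14 | keto acetal: C1 ketone, dimethoxymethyl (C8) on C5 trans to the C6 aryl, C3=C4 methyl enoate, C6/C7 aryls trans | O=C1[C@@H](C(OC)OC)[C@H](c2ccc(OC)c(OC)c2)[C@@H](c2cc(OC)cc(OC)c2)C=C(C(=O)OC)C1 | intermediate
15 | hydroxy acetal: as 14 with C1 carbinol (C1 epimer mixture) | OC1[C@@H](C(OC)OC)[C@H](c2ccc(OC)c(OC)c2)[C@@H](c2cc(OC)cc(OC)c2)C=C(C(=O)OC)C1 | intermediate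
16 | collidinium acetal salt: C1 triethylsilyl ether, C8 bearing methoxy and N-(2,4,6-trimethylpyridinium), triflate counter-ion | CC[Si](CC)(CC)OC1[C@@H](C(OC)[n+]2c(C)cc(C)cc2C)[C@H](c2ccc(OC)c(OC)c2)[C@@H](c2cc(OC)cc(OC)c2)C=C(C(=O)OC)C1.[O-]S(=O)(=O)C(F)(F)F | intermediate
17 | silyloxy aldehyde: C1 triethylsilyl ether, formyl (C8) on C5 trans to the C6 aryl, C3=C4 methyl enoate | CC[Si](CC)(CC)OC1[C@@H](C=O)[C@H](c2ccc(OC)c(OC)c2)[C@@H](c2cc(OC)cc(OC)c2)C=C(C(=O)OC)C1 | intermediate
18 | bicyclo[3.2.1]octane hydroxy ester: C8 carbinol bridge (syn to the C7 aryl, anti to the C6 aryl), C3 methyl ester, C1 triethylsilyl ether; C1, C3, C8 unassigned | CC[Si](CC)(CC)OC1CC(C(=O)OC)[C@@H]2C(O)[C@H]1[C@H](c1ccc(OC)c(OC)c1)[C@H]2c1cc(OC)cc(OC)c1 | intermediate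
19 | diol: as 18 with C3 hydroxymethyl | CC[Si](CC)(CC)OC1CC(CO)[C@@H]2C(O)[C@H]1[C@H](c1ccc(OC)c(OC)c1)[C@H]2c1cc(OC)cc(OC)c1 | intermediate
20 | keto aldehyde: C8 ketone, C3 formyl, C1 triethylsilyl ether | CC[Si](CC)(CC)OC1CC(C=O)[C@@H]2C(=O)[C@H]1[C@H](c1ccc(OC)c(OC)c1)[C@H]2c1cc(OC)cc(OC)c1 | intermediate
21 | 3,4-dimethoxybenzyl alcohol | COc1ccc(CO)cc1OC | starting material
22 | diethyl (3,4-dimethoxybenzyl)phosphonate | CCOP(=O)(Cc1ccc(OC)c(OC)c1)OCC | intermediate
23 | TES ether: C3 (E)-3,4-dimethoxystyryl, C8 ketone, C1 triethylsilyl ether | CC[Si](CC)(CC)OC1CC(/C=C/c3ccc(OC)c(OC)c3)[C@@H]2C(=O)[C@H]1[C@H](c1ccc(OC)c(OC)c1)[C@H]2c1cc(OC)cc(OC)c1 | intermediate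
24 | hydroxy styryl ketone: as 23 with free C1 carbinol | OC1CC(/C=C/c3ccc(OC)c(OC)c3)[C@@H]2C(=O)[C@H]1[C@H](c1ccc(OC)c(OC)c1)[C@H]2c1cc(OC)cc(OC)c1 | intermediate
25 | diketone: C1 and C8 ketones, (E)-styryl on sp3 C3 | O=C1CC(/C=C/c3ccc(OC)c(OC)c3)[C@@H]2C(=O)[C@H]1[C@H](c1ccc(OC)c(OC)c1)[C@H]2c1cc(OC)cc(OC)c1 | intermediate
26 | TMS enol ether of 25 (C1=C2) | C[Si](C)(C)OC1=CC(/C=C/c3ccc(OC)c(OC)c3)[C@@H]2C(=O)[C@H]1[C@H](c1ccc(OC)c(OC)c1)[C@H]2c1cc(OC)cc(OC)c1 | intermediate
27 | hexa-O-methyljezonodione, (1S,5R,6R,7R)-7-(3,4-dimethoxyphenyl)-6-(3,5-dimethoxyphenyl)-4-[(E)-2-(3,4-dimethoxyphenyl)ethenyl]bicyclo[3.2.1]oct-3-ene-2,8-dione | O=C1C=C(/C=C/c3ccc(OC)c(OC)c3)[C@@H]2C(=O)[C@H]1[C@H](c1ccc(OC)c(OC)c1)[C@H]2c1cc(OC)cc(OC)c1 | intermediate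
28 | jezonodione, (1S,5R,6R,7R)-7-(3,4-dihydroxyphenyl)-6-(3,5-dihydroxyphenyl)-4-[(E)-2-(3,4-dihydroxyphenyl)ethenyl]bicyclo[3.2.1]oct-3-ene-2,8-dione | O=C1C=C(/C=C/c2ccc(O)c(O)c2)[C@@H]2C(=O)[C@H]1[C@H](c1ccc(O)c(O)c1)[C@H]2c1cc(O)cc(O)c1 | target

**Step count**

Total: 19 steps. Longest linear sequence: 15 steps (steps 4–14 and 16–19).

**Steps most likely to fail, with fallbacks**

Step 8. The Z-aryl group has to point inward in the boat transition state, so the Cope shift may be slow enough for the push–pull cyclopropane to open to a zwitterion, with loss of stereochemical fidelity or diversion to five-membered products; the carbene may also attack the wrong alkene. The fallback sets out from 10 and 5 and returns at 13. Enone 10 is isomerised with catalytic iodine to (E)-4-(3,4-dimethoxyphenyl)but-3-en-2-one F1 (also available by aldol condensation), which is silylated as in step 7 to the (E)-siloxydiene F2. With 5 and Rh2(S-DOSP)4 this should give the all-outward cis-divinylcyclopropane F3, which rearranges without heating to the cis-6,7-diaryl cycloheptadiene F4 (3R,4R in the numbering of 13; C6 already correct). C7 in F4 is benzylic and γ to the enoate, so equilibration with DBU in warm toluene through the dienolate should epimerise it to the more stable trans isomer 13.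

Step 12. If the seven-membered ring does not readily adopt the conformer that holds C8 over C4, the ketyl may instead dimerise (pinacol coupling) or simply be reduced to the alcohol. The fallback sets out from 17 and returns at 19. An intramolecular Stetter reaction of 17 (2-pentafluorophenyl-6,7-dihydro-5H-pyrrolo[2,1-c][1,2,4]triazol-2-ium tetrafluoroborate, KN(SiMe3)2, toluene, warmed as needed) adds the aldehyde as an acyl anion equivalent to C4 of the enoate. This gives directly the C8 ketone, the bicyclic keto ester F5, by a polar pathway that cannot dimerise and tolerates heating. LiAlH4 then reduces ketone and ester together to diol 19.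

Step 9. The Lewis acid may ionise the product acetal again, leading to loss of methanol to a methoxymethylene ketone, capture of the oxocarbenium ion by the neighbouring dimethoxyphenyl ring, or migration of C3=C4 into conjugation with the new ketone. The fallback sets out from 13 and returns at 17. A Mukaiyama aldol reaction of 13 with aqueous formaldehyde and Sc(OTf)3 in THF gives the C5 hydroxymethyl ketone F6 (again anti to the C6 aryl, and epimerisable to the trans isomer). Luche reduction gives the 1,3-diol F7, and TESCl/imidazole the bis(triethylsilyl) ether F8. Swern conditions, which oxidise a primary triethylsilyl ether in the presence of a secondary one, convert F8 into aldehyde 17.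

**Further compounds**

F1 | step 8 | (E)-4-(3,4-dimethoxyphenyl)but-3-en-2-one | CC(=O)/C=C/c1ccc(OC)c(OC)c1
F2 | step 8 | (E)-2-(tert-butyldimethylsilyloxy)-4-(3,4-dimethoxyphenyl)buta-1,3-diene | C=C(O[Si](C)(C)C(C)(C)C)/C=C/c1ccc(OC)c(OC)c1
F3 | step 8 | cis-divinylcyclopropane with both aryl alkenes E (mirror-image ring configuration to 12) | COC(=O)[C@]1(/C=C/c2cc(OC)cc(OC)c2)C[C@@]1(O[Si](C)(C)C(C)(C)C)/C=C/c1ccc(OC)c(OC)c1
F4 | step 8 | methyl (3R,4R)-6-(tert-butyldimethylsilyloxy)-4-(3,4-dimethoxyphenyl)-3-(3,5-dimethoxyphenyl)cyclohepta-1,5-diene-1-carboxylate (cis-diaryl C7 epimer of 13) | CC(C)(C)[Si](C)(C)OC1=C[C@H](c2ccc(OC)c(OC)c2)[C@H](c2cc(OC)cc(OC)c2)C=C(C(=O)OC)C1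
F5 | step 12 | bicyclic keto ester: C8 ketone, C3 methyl ester, C1 triethylsilyl ether | CC[Si](CC)(CC)OC1CC(C(=O)OC)[C@@H]2C(=O)[C@H]1[C@H](c1ccc(OC)c(OC)c1)[C@H]2c1cc(OC)cc(OC)c1
F6 | step 9 | C5 hydroxymethyl C1 ketone (hydroxymethyl trans to the C6 aryl), C3=C4 methyl enoate | O=C1[C@@H](CO)[C@H](c2ccc(OC)c(OC)c2)[C@@H](c2cc(OC)cc(OC)c2)C=C(C(=O)OC)C1
F7 | step 9 | 1,3-diol: C1 carbinol and C5 hydroxymethyl | OC1[C@@H](CO)[C@H](c2ccc(OC)c(OC)c2)[C@@H](c2cc(OC)cc(OC)c2)C=C(C(=O)OC)C1
F8 | step 9 | bis(triethylsilyl) ether of F7 | CC[Si](CC)(CC)OC1[C@@H](CO[Si](CC)(CC)CC)[C@H](c2ccc(OC)c(OC)c2)[C@@H](c2cc(OC)cc(OC)c2)C=C(C(=O)OC)C1
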